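**Strategy.** The target is cut at its two (E)-2-(hydroxymethyl)acrylate C=C bonds: two Horner–Wadsworth–Emmons olefinations, the second joining a ring-A hydroxy-lactone phosphonate to a ring-B butenolide aldehyde. Everything rests on the butenolide fused to the cyclohexene of the acyl half: its ring O–C(=O) unit, lying between the exocyclic allylic CH2 and the vinylic ring carbon, is carbon dioxide. A 1-bromo-2-(chloromethyl)cyclohexene, whose ring C=C holds a latent vinyl anion cis to an allylic electrophile, is lithiated and carboxylated; the new carboxylate then displaces chloride. One pot thus forms the C–C(=O) and CH2–O bonds of the lactone, a formal (3+2) annulation with CO2.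

Key step: step 5

Remark on the chemistry: allyl diethylphosphonoacetate, diisopropylzinc, benzyl chloromethyl ether, the binaphthol-derived phosphoramidite ligand and the diphenylprolinol silyl ether catalyst are taken as commercial. Ring B is the cyclohexene of the acyl half; ring A is the cyclohexane that carries the tertiary ester and the free acid.

**Ring B: butenolide aldehyde 12**

Step 1
Reactants: 1 cyclohex-2-en-1-one
Product: 3 (2S,3R)-2-[(benzyloxy)methyl]-3-(propan-2-yl)cyclohexan-1-one, via zinc enolate 2 (not isolated)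
Conditions: Cu(OTf)2 (2 mol%), (S,R,R)-phosphoramidite ligand [O,O'-(S)-1,1'-binaphthyl-2,2'-diyl N,N-bis((R)-1-phenylethyl)phosphoramidite, 4 mol%], iPr2Zn, toluene, −30 °C; then BnOCH2Cl, HMPA, −30 → 0 °C
Reagents that add atoms: diisopropylzinc CC(C)[Zn]C(C)C; benzyl chloromethyl ether ClCOCc1ccccc1
Why: Copper-catalysed asymmetric conjugate addition of the dialkylzinc (Feringa type) should set the isopropyl-bearing centre through the chiral phosphoramidite–copper complex (this ligand enantiomer is expected to give the 3R enolate sense, its antipode being used otherwise), and the zinc enolate is C-alkylated by the reactive chloromethyl ether anti to the neighbouring isopropyl group, which gives the trans ketone (tandem conjugate addition–enolate alkylation).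

Step 2
Reactants: 3 (2S,3R)-2-[(benzyloxy)methyl]-3-(propan-2-yl)cyclohexan-1-one
Product: 4 (3S,4R)-3-[(benzyloxy)methyl]-2-bromo-4-(propan-2-yl)cyclohex-1-ene-1-carbaldehyde
Conditions: PBr3, DMF, CHCl3, 0 → 23 °C; aq. NaHCO3
Reagents that add atoms: phosphorus tribromide BrP(Br)Br; N,N-dimethylformamide CN(C)C=O; water O
Why: Vilsmeier–Haack–Arnold bromoformylation can deliver a conjugated β-bromo enal only by formylation at the unsubstituted α-CH2, so Br ends on the former carbonyl carbon and CHO on its neighbour, with no stereocentre touched.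

Step 3
Reactants: 4 (3S,4R)-3-[(benzyloxy)methyl]-2-bromo-4-(propan-2-yl)cyclohex-1-ene-1-carbaldehyde
Product: 5 [(3S,4R)-3-[(benzyloxy)methyl]-2-bromo-4-(propan-2-yl)cyclohex-1-en-1-yl]methanol
Conditions: NaBH4, CeCl3·7H2O, MeOH, 0 °C
Reagents that add atoms: none
Why: Luche reduction should give clean 1,2-reduction of the enal to the primary allylic alcohol without touching the vinyl bromide.

Step 4
Reactants: 5 [(3S,4R)-3-[(benzyloxy)methyl]-2-bromo-4-(propan-2-yl)cyclohex-1-en-1-yl]methanol
Product: 7 ({[(1S,6R)-2-bromo-3-(chloromethyl)-6-(propan-2-yl)cyclohex-2-en-1-yl]methoxy}methyl)benzene, via allylic mesylate 6 (not isolated)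
Conditions: MsCl, Et3N, CH2Cl2, 0 °C; then LiCl, DMF, 23 °C
Reagents that add atoms: lithium chloride [Li+].[Cl-]
Why: Mesylation followed by SN2 displacement with chloride is the standard conversion of a primary allylic alcohol into its chloride, and the tetrasubstituted alkene leaves no SN2' outlet.

Step 5
Reactants: 7 ({[(1S,6R)-2-bromo-3-(chloromethyl)-6-(propan-2-yl)cyclohex-2-en-1-yl]methoxy}methyl)benzene
Product: 10 (6R,7R)-7-[(benzyloxy)methyl]-6-(propan-2-yl)-4,5,6,7-tetrahydro-2-benzofuran-1(3H)-one, via vinyllithium 8 (not isolated), via lithium carboxylate 9 (not isolated)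
Conditions: tBuLi (2.05 equiv), THF/Et2O/pentane (4:1:1), −105 °C; CO2 (dry gas), −105 → −78 °C; then DMF, 23 → 45 °C
Reagents that add atoms: carbon dioxide O=C=O
Why: Bromine–lithium exchange with tBuLi at −105 °C should outrun any attack on the primary allylic chloride (Parham-type selectivity for a bromide that carries an alkyl chloride) and gives vinyllithium 8, which adds to CO2 and forms the new C–C(=O) bond in carboxylate 9. On warming in THF/DMF the carboxylate oxygen displaces chloride at the allylic CH2 and forms the CH2–O bond, the known lactonisation of (Z)-4-halobut-2-enoate salts to butenolides; overall this is a formal (3+2) annulation of CO2 onto a vinyl anion/allyl cation synthon, closest to carboxylation of alkenyllithiums followed by carboxylate O-alkylation. The five-membered lactone closes in the 5-exo-tet mode, and the ring C=C holds both termini cis, so no geometric isomer can divert the closure. No stereocentre is formed, and the two existing ones are not at the reacting carbons. The step needs chemoselectivity (exchange before substitution or elimination at CH2Cl, no Wurtz coupling of 8 with 7), which the cryogenic temperature, the second equivalent of tBuLi that destroys tBuBr and the immediate CO2 quench should secure; the benzyl ether is inert.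

Step 6
Reactants: 10 (6R,7R)-7-[(benzyloxy)methyl]-6-(propan-2-yl)-4,5,6,7-tetrahydro-2-benzofuran-1(3H)-one
Product: 11 (6R,7R)-7-(hydroxymethyl)-6-(propan-2-yl)-4,5,6,7-tetrahydro-2-benzofuran-1(3H)-one
Conditions: BCl3, pentamethylbenzene, CH2Cl2, −78 °C; then MeOH, aq. NaHCO3
Reagents that add atoms: none
Why: Lewis-acid debenzylation with a non-basic cation scavenger should cleave the benzyl ether while leaving the tetrasubstituted butenolide alkene, which hydrogenolysis might endanger, untouched.

Step 7
Reactants: 11 (6R,7R)-7-(hydroxymethyl)-6-(propan-2-yl)-4,5,6,7-tetrahydro-2-benzofuran-1(3H)-one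
Product: 12 (4R,5R)-3-oxo-5-(propan-2-yl)-1,3,4,5,6,7-hexahydro-2-benzofuran-4-carbaldehyde
Conditions: Dess–Martin periodinane, NaHCO3, CH2Cl2, 0 → 23 °C
Reagents that add atoms: none
Why: Buffered Dess–Martin oxidation is mild enough to give the α-branched aldehyde without epimerising its allylic α-centre, whose trans arrangement to the isopropyl group is in any case expected to be the more stable one.

**Phosphonate reagents 15 and 16**

Step 8
Reactants: 13 prop-2-en-1-yl 2-(diethoxyphosphoryl)acetate
Product: 14 prop-2-en-1-yl 2-(diethoxyphosphoryl)-3-hydroxypropanoate (racemic)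
Conditions: paraformaldehyde (1.1 equiv), piperidine (cat.), MeOH, 65 °C
Reagents that add atoms: formaldehyde (from paraformaldehyde) C=O
Why: Amine-catalysed hydroxymethylation (aldol addition) of the CH-acidic phosphonoacetate with one equivalent of formaldehyde should stop at the mono-adduct because no strong base is present to drive the olefination with a second formaldehyde.

Step 9
Reactants: 14 prop-2-en-1-yl 2-(diethoxyphosphoryl)-3-hydroxypropanoate
Product: 15 prop-2-en-1-yl 3-{[tert-butyl(dimethyl)silyl]oxy}-2-(diethoxyphosphoryl)propanoate (racemic)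
Conditions: TBSCl, imidazole, CH2Cl2, 0 → 23 °C
Reagents that add atoms: tert-butyldimethylsilyl chloride CC(C)(C)[Si](C)(C)Cl
Why: Standard silylation of a primary alcohol blocks the hydroxyl and suppresses dehydration to the phosphonoacrylate.

Step 10
Reactants: 15 prop-2-en-1-yl 3-{[tert-butyl(dimethyl)silyl]oxy}-2-(diethoxyphosphoryl)propanoate
Product: 16 3-{[tert-butyl(dimethyl)silyl]oxy}-2-(diethoxyphosphoryl)propanoic acid (racemic)
Conditions: Pd(PPh3)4 (cat.), morpholine, THF, 23 °C; dilute citric acid work-up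
Reagents that add atoms: none
Why: Tsuji–Trost deallylation through a π-allylpalladium complex with morpholine as allyl acceptor should free the acid under neutral conditions that leave the silyl ether and phosphonate intact.

**Ring A: hydroxy lactone 30**

Step 11
Reactants: 17 3-methylbutanal; 18 but-3-en-2-one
Product: 19 (2R)-5-oxo-2-(propan-2-yl)hexanal
Conditions: (R)-2-[diphenyl(trimethylsilyloxy)methyl]pyrrolidine (5 mol%), ethyl 3,4-dihydroxybenzoate (20 mol%), neat, 4 °C
Reagents that add atoms: none
Why: Enamine-catalysed Michael addition of the aldehyde to the enone sets the α-centre by attack on the enamine face remote from the diarylmethyl group, expected to give the R aldehyde with this catalyst enantiomer (the antipodal catalyst is used should the sense prove opposite).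

Step 12
Reactants: 19 (2R)-5-oxo-2-(propan-2-yl)hexanal
Product: 20 (4R)-4-(propan-2-yl)cyclohex-2-en-1-one
Conditions: LiOH, iPrOH, 23 °C
Reagents that add atoms: none
Why: Intramolecular aldol condensation of the methyl ketone onto the aldehyde closes the cyclohexenone, and mild hydroxide at room temperature should keep the α-centre from racemising.

Step 13
Reactants: 20 (4R)-4-(propan-2-yl)cyclohex-2-en-1-one
Product: 22 (2R,3R,4R)-3-ethenyl-2-(hydroxymethyl)-4-(propan-2-yl)cyclohexan-1-one, via magnesium enolate 21 (not isolated)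
Conditions: CuBr·SMe2 (10 mol%), CH2=CHMgBr, THF, −78 °C; then CH2O (gas), −78 → −40 °C; aq. NH4Cl
Reagents that add atoms: vinylmagnesium bromide C=C[Mg]Br; formaldehyde C=O
Why: Copper-catalysed conjugate addition of the vinyl Grignard reagent occurs anti to the C-4 isopropyl group, and the regiodefined enolate is hydroxymethylated by formaldehyde anti to the new vinyl group (conjugate addition–aldol trapping), which should give the all-trans, all-equatorial ketone.

Step 14
Reactants: 22 (2R,3R,4R)-3-ethenyl-2-(hydroxymethyl)-4-(propan-2-yl)cyclohexan-1-one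
Product: 23 (2R,3R,4R)-3-ethenyl-4-(propan-2-yl)-2-{[(triethylsilyl)oxy]methyl}cyclohexan-1-one
Conditions: TESCl, imidazole, CH2Cl2, 0 °C
Reagents that add atoms: triethylsilyl chloride CC[Si](Cl)(CC)CC
Why: Silylation under weakly basic conditions protects the β-hydroxy ketone against retro-aldol cleavage and dehydration in the ylide step.

Step 15
Reactants: 23 (2R,3R,4R)-3-ethenyl-4-(propan-2-yl)-2-{[(triethylsilyl)oxy]methyl}cyclohexan-1-one
Product: 24 (3S,4R,5R,6R)-5-ethenyl-6-(propan-2-yl)-4-{[(triethylsilyl)oxy]methyl}-1-oxaspiro[2.5]octane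
Conditions: Me3S+ I−, KN(SiMe3)2, THF, −10 → 0 °C
Reagents that add atoms: trimethylsulfonium iodide C[S+](C)C.[I-]
Why: Corey–Chaykovsky epoxidation with the small, irreversibly adding dimethylsulfonium methylide proceeds by axial attack on the chair ketone, so the new CH2 should stand axial (cis to the equatorial C-4 substituent) and the oxygen equatorial, which sets the quaternary carbinol centre.

Step 16
Reactants: 24 (3S,4R,5R,6R)-5-ethenyl-6-(propan-2-yl)-4-{[(triethylsilyl)oxy]methyl}-1-oxaspiro[2.5]octane
Product: 25 [(3S,4R,5R,6R)-5-ethenyl-6-(propan-2-yl)-1-oxaspiro[2.5]octan-4-yl]methanol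
Conditions: Bu4NF, AcOH, THF, 0 °C
Reagents that add atoms: none
Why: Buffered fluoride desilylation frees the primary alcohol without the acid or alkoxide catalysis that would let it open the epoxide.

Step 17
Reactants: 25 [(3S,4R,5R,6R)-5-ethenyl-6-(propan-2-yl)-1-oxaspiro[2.5]octan-4-yl]methanol
Product: 28 (3aS,6R,7R,7aS)-7-ethenyl-3a-hydroxy-6-(propan-2-yl)hexahydro-2-benzofuran-1(3H)-one, via epoxy aldehyde 26 (not isolated), via epoxy acid 27 (not isolated)
Conditions: TEMPO (cat.), PhI(OAc)2, MeCN/aq. phosphate buffer (pH 7), 23 °C; then 40 °C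
Reagents that add atoms: water O
Why: Oxoammonium (TEMPO) oxidation takes the primary alcohol to the acid, whose carboxylate opens the spiro-epoxide at its unhindered CH2 (the usual lactonisation of β,γ-epoxy acids to β-hydroxy γ-lactones), so the cis-fused lactone and the equatorial tertiary alcohol arise with the configuration fixed in step 15.

Step 18
Reactants: 28 (3aS,6R,7R,7aS)-7-ethenyl-3a-hydroxy-6-(propan-2-yl)hexahydro-2-benzofuran-1(3H)-one
Product: 29 (3aS,4R,5R,7aS)-7a-hydroxy-3-oxo-5-(propan-2-yl)octahydro-2-benzofuran-4-carbaldehyde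
Conditions: O3, CH2Cl2/MeOH, −78 °C; then Me2S
Reagents that add atoms: ozone [O-][O+]=O
Why: Ozonolysis with reductive work-up cleaves the vinyl group, the only alkene present, to the aldehyde.

Step 19
Reactants: 29 (3aS,4R,5R,7aS)-7a-hydroxy-3-oxo-5-(propan-2-yl)octahydro-2-benzofuran-4-carbaldehyde; 15 prop-2-en-1-yl 3-{[tert-butyl(dimethyl)silyl]oxy}-2-(diethoxyphosphoryl)propanoate
Product: 30 prop-2-en-1-yl (2E)-2-({[tert-butyl(dimethyl)silyl]oxy}methyl)-3-[(3aS,4S,5R,7aS)-7a-hydroxy-3-oxo-5-(propan-2-yl)octahydro-2-benzofuran-4-yl]prop-2-enoate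
Conditions: LiCl, DBU, MeCN, 0 → 23 °C
Reagents that add atoms: none
Why: Horner–Wadsworth–Emmons olefination under Masamune–Roush conditions is mild enough for the epimerisable aldehyde and the free tertiary alcohol and should favour the E alkene (ring trans to the ester carbonyl), as is usual for α-substituted phosphonoacetates with α-branched aldehydes.

**Union and deprotection**

Step 20
Reactants: 30 prop-2-en-1-yl (2E)-2-({[tert-butyl(dimethyl)silyl]oxy}methyl)-3-[(3aS,4S,5R,7aS)-7a-hydroxy-3-oxo-5-(propan-2-yl)octahydro-2-benzofuran-4-yl]prop-2-enoate; 16 3-{[tert-butyl(dimethyl)silyl]oxy}-2-(diethoxyphosphoryl)propanoic acid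
Product: 31 the 3-silyloxy-2-(diethoxyphosphoryl)propanoate ester of the tertiary alcohol of 30 (both epimers at the phosphonate carbon)
Conditions: DCC, DMAP (cat.), CH2Cl2, 0 → 23 °C
Reagents that add atoms: none
Why: Steglich esterification of a CH-acidic phosphonoacetic acid can proceed through a phosphonoketene formed from the O-acylisourea, a small and reactive acylating species of the kind that adds to hindered tertiary alcohols, and the catalytic base load keeps β-elimination of the product low.

Step 21
Reactants: 31 the phosphonate ester of step 20; 12 (4R,5R)-3-oxo-5-(propan-2-yl)-1,3,4,5,6,7-hexahydro-2-benzofuran-4-carbaldehyde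
Product: 32 the prop-2-en-1-yl ester of the target with both CH2OH groups as tert-butyldimethylsilyl ethers
Conditions: LiCl, DBU, MeCN, 0 → 23 °C
Reagents that add atoms: none
Why: An intermolecular Horner–Wadsworth–Emmons olefination joins the two halves and builds the second (E)-acrylate (ring B trans to the ester carbonyl) under conditions too weakly basic to deprotonate the lactone α-position or to epimerise 12 appreciably.

Step 22
Reactants: 32 the bis-silyl allyl ester
Product: 33 the target with both CH2OH groups as tert-butyldimethylsilyl ethers (free acid)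
Conditions: Pd(PPh3)4 (cat.), morpholine, THF, 23 °C; dilute citric acid work-up
Reagents that add atoms: none
Why: Tsuji–Trost deallylation removes only the allyl ester, since the allylic silyl ethers, the butenolide and the tertiary ester are not ionised by zerovalent palladium under these conditions.

Step 23
Reactants: 33 the bis-silyl acid
Product: 34 (2E)-3-[(3aS,4S,5R,7aS)-7a-{[(2E)-2-(hydroxymethyl)-3-[(4S,5R)-3-oxo-5-(propan-2-yl)-1,3,4,5,6,7-hexahydro-2-benzofuran-4-yl]prop-2-enoyl]oxy}-3-oxo-5-(propan-2-yl)octahydro-2-benzofuran-4-yl]-2-(hydroxymethyl)prop-2-enoic acid (CNP0238371.2)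
Conditions: HF·pyridine, pyridine, THF, 0 → 23 °C
Reagents that add atoms: none
Why: Buffered HF·pyridine cleaves both primary silyl ethers without the base that would eliminate the β-acyloxy lactone or the strong acid that could ionise the tertiary ester.

**Compound list**

1 | cyclohex-2-en-1-one | O=C1C=CCCC1 | starting material
2 | isopropylzinc (3R)-3-(propan-2-yl)cyclohex-1-en-1-olate | C1=C(O[Zn]C(C)C)CCC[C@@H]1C(C)C | intermediate
3 | (2S,3R)-2-[(benzyloxy)methyl]-3-(propan-2-yl)cyclohexan-1-one | c1ccccc1COC[C@H]1C(=O)CCC[C@@H]1C(C)C | intermediate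
4 | (3S,4R)-3-[(benzyloxy)methyl]-2-bromo-4-(propan-2-yl)cyclohex-1-ene-1-carbaldehyde | c1ccccc1COC[C@H]1C(Br)=C(C=O)CC[C@@H]1C(C)C | intermediate
5 | [(3S,4R)-3-[(benzyloxy)methyl]-2-bromo-4-(propan-2-yl)cyclohex-1-en-1-yl]methanol | c1ccccc1COC[C@H]1C(Br)=C(CO)CC[C@@H]1C(C)C | intermediate
6 | methanesulfonate of 5 | c1ccccc1COC[C@H]1C(Br)=C(COS(C)(=O)=O)CC[C@@H]1C(C)C | intermediate
7 | ({[(1S,6R)-2-bromo-3-(chloromethyl)-6-(propan-2-yl)cyclohex-2-en-1-yl]methoxy}methyl)benzene | c1ccccc1COC[C@H]1C(Br)=C(CCl)CC[C@@H]1C(C)C | intermediate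
8 | vinyllithium: compound 7 with Li in place of Br (stereocentres as in 7) | c1ccccc1COC[C@H]1C([Li])=C(CCl)CC[C@@H]1C(C)C | intermediate
9 | lithium carboxylate: compound 7 with CO2Li in place of Br (stereocentres as in 7) | c1ccccc1COC[C@H]1C(C(=O)[O-])=C(CCl)CC[C@@H]1C(C)C.[Li+] | intermediate
10 | (6R,7R)-7-[(benzyloxy)methyl]-6-(propan-2-yl)-4,5,6,7-tetrahydro-2-benzofuran-1(3H)-one | c1ccccc1COC[C@H]1C2=C(CC[C@@H]1C(C)C)COC2=O | intermediate
11 | (6R,7R)-7-(hydroxymethyl)-6-(propan-2-yl)-4,5,6,7-tetrahydro-2-benzofuran-1(3H)-one | OC[C@H]1C2=C(CC[C@@H]1C(C)C)COC2=O | intermediate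
12 | (4R,5R)-3-oxo-5-(propan-2-yl)-1,3,4,5,6,7-hexahydro-2-benzofuran-4-carbaldehyde | O=C[C@H]1C2=C(CC[C@@H]1C(C)C)COC2=O | intermediate
13 | prop-2-en-1-yl 2-(diethoxyphosphoryl)acetate | C=CCOC(=O)CP(=O)(OCC)OCC | starting material
14 | prop-2-en-1-yl 2-(diethoxyphosphoryl)-3-hydroxypropanoate (racemic) | C=CCOC(=O)C(CO)P(=O)(OCC)OCC | intermediate
15 | prop-2-en-1-yl 3-{[tert-butyl(dimethyl)silyl]oxy}-2-(diethoxyphosphoryl)propanoate (racemic) | C=CCOC(=O)C(CO[Si](C)(C)C(C)(C)C)P(=O)(OCC)OCC | intermediate
16 | 3-{[tert-butyl(dimethyl)silyl]oxy}-2-(diethoxyphosphoryl)propanoic acid (racemic) | OC(=O)C(CO[Si](C)(C)C(C)(C)C)P(=O)(OCC)OCC | intermediate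
17 | 3-methylbutanal | CC(C)CC=O | starting material
18 | but-3-en-2-one | CC(=O)C=C | starting material
19 | (2R)-5-oxo-2-(propan-2-yl)hexanal | CC(C)[C@H](C=O)CCC(C)=O | intermediate
20 | (4R)-4-(propan-2-yl)cyclohex-2-en-1-one | CC(C)[C@H]1CCC(=O)C=C1 | intermediate
21 | bromomagnesium (3R,4R)-3-ethenyl-4-(propan-2-yl)cyclohex-1-en-1-olate | CC(C)[C@H]1CCC(O[Mg]Br)=C[C@@H]1C=C | intermediate
22 | (2R,3R,4R)-3-ethenyl-2-(hydroxymethyl)-4-(propan-2-yl)cyclohexan-1-one | CC(C)[C@H]1CCC(=O)[C@@H](CO)[C@@H]1C=C | intermediate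
23 | (2R,3R,4R)-3-ethenyl-4-(propan-2-yl)-2-{[(triethylsilyl)oxy]methyl}cyclohexan-1-one | CC(C)[C@H]1CCC(=O)[C@@H](CO[Si](CC)(CC)CC)[C@@H]1C=C | intermediate
24 | (3S,4R,5R,6R)-5-ethenyl-6-(propan-2-yl)-4-{[(triethylsilyl)oxy]methyl}-1-oxaspiro[2.5]octane | CC(C)[C@H]1CC[C@@]3(CO3)[C@@H](CO[Si](CC)(CC)CC)[C@@H]1C=C | intermediate
25 | [(3S,4R,5R,6R)-5-ethenyl-6-(propan-2-yl)-1-oxaspiro[2.5]octan-4-yl]methanol | CC(C)[C@H]1CC[C@@]3(CO3)[C@@H](CO)[C@@H]1C=C | intermediate
26 | epoxy aldehyde: compound 25 with CHO in place of CH2OH (same spatial arrangement) | CC(C)[C@H]1CC[C@@]3(CO3)[C@@H](C=O)[C@@H]1C=C | intermediate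
27 | epoxy acid: compound 25 with CO2H in place of CH2OH (same spatial arrangement) | CC(C)[C@H]1CC[C@@]3(CO3)[C@@H](C(=O)O)[C@@H]1C=C | intermediate
28 | (3aS,6R,7R,7aS)-7-ethenyl-3a-hydroxy-6-(propan-2-yl)hexahydro-2-benzofuran-1(3H)-one | CC(C)[C@H]1CC[C@@]2(O)COC(=O)[C@H]2[C@@H]1C=C | intermediate
29 | (3aS,4R,5R,7aS)-7a-hydroxy-3-oxo-5-(propan-2-yl)octahydro-2-benzofuran-4-carbaldehyde | CC(C)[C@H]1CC[C@@]2(O)COC(=O)[C@H]2[C@@H]1C=O | intermediate
30 | prop-2-en-1-yl (2E)-2-({[tert-butyl(dimethyl)silyl]oxy}methyl)-3-[(3aS,4S,5R,7aS)-7a-hydroxy-3-oxo-5-(propan-2-yl)octahydro-2-benzofuran-4-yl]prop-2-enoate | CC(C)[C@H]1CC[C@@]2(O)COC(=O)[C@H]2[C@@H]1/C=C(\CO[Si](C)(C)C(C)(C)C)C(=O)OCC=C | intermediate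
31 | 3-silyloxy-2-(diethoxyphosphoryl)propanoate ester of the tertiary alcohol of 30 (both epimers at the phosphonate carbon) | CC(C)[C@H]1CC[C@@]2(OC(=O)C(CO[Si](C)(C)C(C)(C)C)P(=O)(OCC)OCC)COC(=O)[C@H]2[C@@H]1/C=C(\CO[Si](C)(C)C(C)(C)C)C(=O)OCC=C | intermediate
32 | prop-2-en-1-yl ester of the target with both CH2OH groups as tert-butyldimethylsilyl ethers | CC(C)[C@H]1CC[C@@]2(OC(=O)/C(=C/[C@H]3C4=C(CC[C@@H]3C(C)C)COC4=O)CO[Si](C)(C)C(C)(C)C)COC(=O)[C@H]2[C@@H]1/C=C(\CO[Si](C)(C)C(C)(C)C)C(=O)OCC=C | intermediate
33 | target with both CH2OH groups as tert-butyldimethylsilyl ethers (free acid) | CC(C)[C@H]1CC[C@@]2(OC(=O)/C(=C/[C@H]3C4=C(CC[C@@H]3C(C)C)COC4=O)CO[Si](C)(C)C(C)(C)C)COC(=O)[C@H]2[C@@H]1/C=C(\CO[Si](C)(C)C(C)(C)C)C(=O)O | intermediate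
34 | (2E)-3-[(3aS,4S,5R,7aS)-7a-{[(2E)-2-(hydroxymethyl)-3-[(4S,5R)-3-oxo-5-(propan-2-yl)-1,3,4,5,6,7-hexahydro-2-benzofuran-4-yl]prop-2-enoyl]oxy}-3-oxo-5-(propan-2-yl)octahydro-2-benzofuran-4-yl]-2-(hydroxymethyl)prop-2-enoic acid | CC(C)[C@H]1CC[C@@]2(OC(=O)/C(=C/[C@H]3C4=C(CC[C@@H]3C(C)C)COC4=O)CO)COC(=O)[C@H]2[C@@H]1/C=C(\CO)C(=O)O | target

**Step count.** Total: 23 steps. Longest linear sequence: 13 steps (steps 11–23).

**Steps most likely to fail**

Step 5. The risk is attack of tBuLi on the allylic chloride, or coupling of vinyllithium 8 with unreacted 7, before carboxylation, and slow ring closure of carboxylate 9. The fallback sets out from bromo allylic alcohol 5 and closes the lactone by palladium-catalysed carbonylative lactonisation (Pd(PPh3)4 cat., CO 1 atm, Et3N, MeCN, 60 °C): oxidative addition into the C–Br bond, CO insertion and capture of the acylpalladium by the neighbouring CH2OH. It avoids organolithium chemistry and the chloride altogether, gives up the carbon dioxide closure, and comes back to the route at butenolide 10. It makes no new compound (F0).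

Step 21. The risk is slow olefination between the hindered α-substituted phosphonate and the α-branched aldehyde, so that base-induced loss of the tertiary acyloxy group from the β-acyloxy lactone or epimerisation of 12 competes. The fallback sets out from aldehyde 12 and alcohol 30 and forms the acrylate before the ester. Aldehyde 12 is olefinated with the small phosphonate 15 (LiCl, DBU, MeCN) to the allyl (E)-acrylate of the ring-B half F1. Deallylation (Pd(PPh3)4, morpholine) gives the ring-B acrylic acid F2. This acid is activated with 2,4,6-trichlorobenzoyl chloride and Et3N as the Yamaguchi mixed anhydride F3 and esterified with tertiary alcohol 30 (DMAP, toluene, 40 °C). The sequence comes back to the route at 32 and makes steps 10 and 20 unnecessary.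

Step 20. The risk is loss of silanolate from the activated acid (to a phosphonoacrylate) and incomplete acylation of the hindered tertiary alcohol. The fallback sets out from 30 and installs the side arm in stages. Alcohol 30 is acylated with commercial diethylphosphonoacetic acid (DCC, DMAP cat., CH2Cl2), which has no β-leaving group and reacts through the parent phosphonoketene, to give the phosphonoacetate of the tertiary alcohol F4. Hydroxymethylation (paraformaldehyde, piperidine cat., as in step 8) gives the 3-hydroxy-2-phosphonopropanoate F5. Silylation (TBSCl, imidazole) comes back to the route at 31.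

**Further compounds**

F0 | step 5 | none | none
F1 | step 21 | prop-2-en-1-yl (2E)-2-({[tert-butyl(dimethyl)silyl]oxy}methyl)-3-[(4S,5R)-3-oxo-5-(propan-2-yl)-1,3,4,5,6,7-hexahydro-2-benzofuran-4-yl]prop-2-enoate | C=CCOC(=O)/C(=C/[C@H]1C2=C(CC[C@@H]1C(C)C)COC2=O)CO[Si](C)(C)C(C)(C)C
F2 | step 21 | (2E)-2-({[tert-butyl(dimethyl)silyl]oxy}methyl)-3-[(4S,5R)-3-oxo-5-(propan-2-yl)-1,3,4,5,6,7-hexahydro-2-benzofuran-4-yl]prop-2-enoic acid | OC(=O)/C(=C/[C@H]1C2=C(CC[C@@H]1C(C)C)COC2=O)CO[Si](C)(C)C(C)(C)C
F3 | step 21 | mixed anhydride of F2 with 2,4,6-trichlorobenzoic acid | O=C(OC(=O)/C(=C/[C@H]1C2=C(CC[C@@H]1C(C)C)COC2=O)CO[Si](C)(C)C(C)(C)C)c1c(Cl)cc(Cl)cc1Cl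
F4 | step 20 | 2-(diethoxyphosphoryl)acetate ester of the tertiary alcohol of 30 | CC(C)[C@H]1CC[C@@]2(OC(=O)CP(=O)(OCC)OCC)COC(=O)[C@H]2[C@@H]1/C=C(\CO[Si](C)(C)C(C)(C)C)C(=O)OCC=C
F5 | step 20 | 2-(diethoxyphosphoryl)-3-hydroxypropanoate ester of the tertiary alcohol of 30 (both epimers at the phosphonate carbon) | CC(C)[C@H]1CC[C@@]2(OC(=O)C(CO)P(=O)(OCC)OCC)COC(=O)[C@H]2[C@@H]1/C=C(\CO[Si](C)(C)C(C)(C)C)C(=O)OCC=C
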